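The data are calculated with made-up constants, and the scatter is random.

At 170 min the autumn run shows 0.0317 M of product, so 0.0483 M of coupling partner, the limiting reagent by charge, is still in that flask, yet its rate has sunk.

common to all: starting material 0.100 M; coupling partner 0.0800 M
- autumn: free catalyst 0.00200 M
- noon: free catalyst 0.00100 M
- summer: free catalyst 0.00200 M; time 680 min

| run | time / min | [product] / M |
|---|---|---|
| autumn run | 34 | 0.0189 |
| autumn run | 68 | 0.0255 |
| autumn run | 100 | 0.0286 |
| autumn run | 140 | 0.0296 |
| autumn run | 170 | 0.0317 |
| noon run | 34 | 0.0141 |
| noon run | 68 | 0.0178 |
| noon run | 100 | 0.0214 |
| noon run | 140 | 0.0229 |
| noon run | 170 | 0.0248 |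

(each reading ± 5 × 10⁻⁴ M)

- Overall: starting material + coupling partner -> product, with free catalyst as catalyst.
- Constant volume, constant temperature.
- An order is taken over about fifteen percent of the charge, up and down.

1. apparent order in [free catalyst] of the starting rate, round the charge of the autumn run (the rate where two percent of its starting material have turned into product)
2. product in the summer run at 680 min, as a share of the starting material charged

In the autumn run the rate is 1.94 × 10⁻⁴ M min⁻¹ between the first two readings and 4.43 × 10⁻⁵ M min⁻¹ between the third and the last. The midpoints of those spans lie 84.0 min apart, which gives 56.8 min. That is the rate lifetime, the time in which the rate of product formation falls by a factor e. If the fall goes on so, the product still to come is the present rate times this lifetime: 0.00136 M after the last reading. The summer run has the autumn charge, and 680 min lies 8.98 lifetimes beyond that reading, so I expect 33.1%.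

But the noon readings, reckoned the same way, give 104 min, a longer lifetime. Their late difference carries a scatter of 20.8%, so I can't dismiss it. Put into the autumn tail, it gives 35.0%, and I stay between these two figures.

The order meets a similar doubt. The first readings of the two runs give 0.423, but by then each rate has already decayed. Taking each run back to its start with its own lifetime gives 0.604, a chord across a halved charge rather than the local order asked for.

The forecast says an order of 1 (range 0.75 to 1.3) and a yield of 42% (range 35% to 48%), on the ground “That fits second-order catalyst loss”. Its yield stands above mine.

The simulation gives an order of 0.62 and 31.9%, 1.2 percentage points under my lifetime count.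

    2 free catalyst ⇌ catalyst dimer, settled at all times (1810 M⁻¹)
    free catalyst + starting material + coupling partner → product + free catalyst (201.6 M⁻² min⁻¹)
    starting material → decomposed substrate (0.01236 min⁻¹)
    2 starting material → homo dimer (0.04722 M⁻¹ min⁻¹)

Where two percent of its starting material had turned, the autumn run made product at 9.1 × 10⁻⁴ M min⁻¹. At the charge, decomposition and homo dimer formation together took starting material at 0.00218 M min⁻¹, which gives it a first lifetime of 45.9 min by those two steps. My autumn rate lifetime of 56.8 min lies above that and below the 80.9 min of decomposition by itself. Counted in decomposition lifetimes, 680 min is 8.40 of them, which takes starting material in the summer run under 2.24 × 10⁻⁵ M, while 0.0481 M of coupling partner remains.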